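**Retrosynthetic overview**
- Target ⇐ benzylic silyl ether of the same skeleton carrying Br in place of CO2Me; the ester is installed late by Pd-catalysed methoxycarbonylation, so no ester has to survive the hydride steps.
- C9 methyl ⇐ CH2OTs ⇐ CH2OH ⇐ C9 acyl carbon of an N-acyl oxazolidinone.
- Key C7–C8 bond: Evans syn glycolate aldol of 3,4-dimethoxybenzaldehyde with the boron enolate of an (R)-4-benzyl-3-(aryloxyacetyl)oxazolidin-2-one; this sets both stereocentres (syn adduct = threo, 7S,8S).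
- Aryloxyacetyl imide ⇐ 4-bromo-2-methoxyphenol + ethyl bromoacetate + (R)-4-benzyl-2-oxazolidinone.
- No ring is formed: both benzene rings are bought, and the oxazolidinone is a purchased auxiliary that is cleaved off and recovered.

Assumption: the SMILES is read as the (7S,8S) = (1S,2S) threo isomer, with neolignan numbering (C7 carbinol carbon, C8 ether-bearing carbon, C9 methyl carbon).

**Route**

Step 1
Reactants: 1 4-bromo-2-methoxyphenol; 2 ethyl bromoacetate
Product: 3 ethyl 2-(4-bromo-2-methoxyphenoxy)acetate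
Conditions: K2CO3, acetone, reflux
Reagents that add atoms: none
Why: Williamson ether synthesis, an SN2 displacement of an activated α-bromo ester by the phenoxide, is clean for guaiacol-type phenols.

Step 2
Reactants: 3 ethyl 2-(4-bromo-2-methoxyphenoxy)acetate
Product: 5 2-(4-bromo-2-methoxyphenoxy)acetic acid, via lithium carboxylate 4 (not isolated)
Conditions: LiOH·H2O, THF/H2O, rt; then 1 M HCl
Reagents that add atoms: lithium hydroxide, [Li+].[OH-]
Why: Saponification of an unhindered ethyl ester has no competing functionality here, and acidification precipitates the aryloxyacetic acid.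

Step 3
Reactants: 5 2-(4-bromo-2-methoxyphenoxy)acetic acid; 6 (R)-4-benzyl-2-oxazolidinone
Product: 8 (R)-4-benzyl-3-[2-(4-bromo-2-methoxyphenoxy)acetyl]oxazolidin-2-one, via mixed pivalic anhydride 7 (not isolated)
Conditions: t-BuCOCl, Et3N, THF, −20 °C; then 6, LiCl, −20 °C → rt
Reagents that add atoms: none
Why: N-acylation through a mixed anhydride, in which the hindered pivaloyl carbonyl steers the LiCl-activated oxazolidinone onto the aryloxyacetyl carbonyl.

Step 4
Reactants: 8 (R)-4-benzyl-3-[2-(4-bromo-2-methoxyphenoxy)acetyl]oxazolidin-2-one; 9 3,4-dimethoxybenzaldehyde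
Product: 12 (R)-4-benzyl-3-[(2R,3S)-2-(4-bromo-2-methoxyphenoxy)-3-(3,4-dimethoxyphenyl)-3-hydroxypropanoyl]oxazolidin-2-one, via Z-dibutylboron enolate 10 (not isolated), via dibutylboron aldolate 11 (not isolated)
Conditions: n-Bu2BOTf, i-Pr2NEt, CH2Cl2, −78 → 0 °C; 9, −78 → 0 °C; then pH 7 buffer, MeOH, 30% H2O2, 0 °C
Reagents that add atoms: none
Why: Evans syn aldol, in which soft enolisation gives only the Z-boron enolate and the chair Zimmerman–Traxler transition state, with the aldehyde approaching the face away from the benzyl group, delivers the 2,3-syn (2R,3S) adduct that corresponds to 7S,8S in the target.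

Step 5
Reactants: 12 (R)-4-benzyl-3-[(2R,3S)-2-(4-bromo-2-methoxyphenoxy)-3-(3,4-dimethoxyphenyl)-3-hydroxypropanoyl]oxazolidin-2-one
Product: 13 (R)-4-benzyl-3-[(2R,3S)-2-(4-bromo-2-methoxyphenoxy)-3-(tert-butyldimethylsilyloxy)-3-(3,4-dimethoxyphenyl)propanoyl]oxazolidin-2-one
Conditions: t-BuMe2SiOTf, 2,6-lutidine, CH2Cl2, −78 → 0 °C
Reagents that add atoms: tert-butyldimethylsilyl triflate, CC(C)(C)[Si](C)(C)OS(=O)(=O)C(F)(F)F
Why: Silylation with a silyl triflate and a hindered base protects the benzylic aldol hydroxyl at low temperature without retro-aldol or C2 epimerisation, which blocks retro-aldol, oxetane formation and over-sulfonylation later.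

Step 6
Reactants: 13 (R)-4-benzyl-3-[(2R,3S)-2-(4-bromo-2-methoxyphenoxy)-3-(tert-butyldimethylsilyloxy)-3-(3,4-dimethoxyphenyl)propanoyl]oxazolidin-2-one
Product: 14 (2S,3S)-2-(4-bromo-2-methoxyphenoxy)-3-(tert-butyldimethylsilyloxy)-3-(3,4-dimethoxyphenyl)propan-1-ol
Conditions: LiBH4, MeOH (1 equiv per LiBH4), THF, 0 °C
Reagents that add atoms: none
Why: Reductive cleavage of the auxiliary by borohydride attack at the exocyclic imide carbonyl gives the primary alcohol without touching the aryl bromide, silyl ether or either stereocentre.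

Step 7
Reactants: 14 (2S,3S)-2-(4-bromo-2-methoxyphenoxy)-3-(tert-butyldimethylsilyloxy)-3-(3,4-dimethoxyphenyl)propan-1-ol
Product: 15 (2S,3S)-2-(4-bromo-2-methoxyphenoxy)-3-(tert-butyldimethylsilyloxy)-3-(3,4-dimethoxyphenyl)propyl 4-methylbenzenesulfonate
Conditions: TsCl, Et3N, 4-(dimethylamino)pyridine (cat.), CH2Cl2, 0 °C → rt
Reagents that add atoms: p-toluenesulfonyl chloride, Cc1ccc(cc1)S(Cl)(=O)=O
Why: Sulfonylation of the only free hydroxyl, a primary alcohol, turns C9–O into a leaving group.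

Step 8
Reactants: 15 (2S,3S)-2-(4-bromo-2-methoxyphenoxy)-3-(tert-butyldimethylsilyloxy)-3-(3,4-dimethoxyphenyl)propyl 4-methylbenzenesulfonate
Product: 16 tert-butyl{[(1S,2S)-2-(4-bromo-2-methoxyphenoxy)-1-(3,4-dimethoxyphenyl)propoxy]}dimethylsilane
Conditions: LiEt3BH, THF, 0 °C → rt
Reagents that add atoms: none
Why: Hydride SN2 displacement of a primary tosylate by the strongly nucleophilic triethylborohydride gives the C9 methyl group, while the aryl bromide, silyl ether and aryl ethers are inert at this temperature.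

Step 9
Reactants: 16 tert-butyl{[(1S,2S)-2-(4-bromo-2-methoxyphenoxy)-1-(3,4-dimethoxyphenyl)propoxy]}dimethylsilane
Product: 17 methyl 4-{[(1S,2S)-1-(tert-butyldimethylsilyloxy)-1-(3,4-dimethoxyphenyl)propan-2-yl]oxy}-3-methoxybenzoate
Conditions: Pd(OAc)2 (3 mol%), 4,5-bis(diphenylphosphino)-9,9-dimethylxanthene (6 mol%), CO (1 atm), Et3N, MeOH/toluene, 75 °C
Reagents that add atoms: carbon monoxide, [C-]#[O+]; methanol, CO
Why: Palladium-catalysed alkoxycarbonylation, in which zerovalent palladium formed in situ adds oxidatively to the aryl C–Br bond, CO inserts and methanolysis of the acylpalladium species releases the methyl ester.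

Step 10
Reactants: 17 methyl 4-{[(1S,2S)-1-(tert-butyldimethylsilyloxy)-1-(3,4-dimethoxyphenyl)propan-2-yl]oxy}-3-methoxybenzoate
Product: 18 methyl 4-{[(1S,2S)-1-(3,4-dimethoxyphenyl)-1-hydroxypropan-2-yl]oxy}-3-methoxybenzoate
Conditions: Bu4NF, AcOH (1:1), THF, 0 °C → rt
Reagents that add atoms: none
Why: Fluoride-mediated desilylation, buffered with acetic acid, frees the benzylic alcohol without ester hydrolysis or ionisation of the electron-rich benzylic centre, so the 7S,8S configuration is kept.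

**Compound list**

1 | 4-bromo-2-methoxyphenol | COc1cc(Br)ccc1O | starting material
2 | ethyl bromoacetate | CCOC(=O)CBr | starting material
3 | ethyl 2-(4-bromo-2-methoxyphenoxy)acetate | CCOC(=O)COc1ccc(Br)cc1OC | intermediate
4 | lithium 2-(4-bromo-2-methoxyphenoxy)acetate | [Li+].[O-]C(=O)COc1ccc(Br)cc1OC | intermediate
5 | 2-(4-bromo-2-methoxyphenoxy)acetic acid | OC(=O)COc1ccc(Br)cc1OC | intermediate
6 | (R)-4-benzyl-2-oxazolidinone | O=C1N[C@H](Cc2ccccc2)CO1 | starting material
7 | 2-(4-bromo-2-methoxyphenoxy)acetic pivalic anhydride | CC(C)(C)C(=O)OC(=O)COc1ccc(Br)cc1OC | intermediate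
8 | (R)-4-benzyl-3-[2-(4-bromo-2-methoxyphenoxy)acetyl]oxazolidin-2-one | COc1cc(Br)ccc1OCC(=O)N1[C@H](Cc2ccccc2)COC1=O | intermediate
9 | 3,4-dimethoxybenzaldehyde | COc1ccc(C=O)cc1OC | starting material
10 | (Z)-dibutylboron enolate of 8 | CCCCB(CCCC)O/C(=C\Oc1ccc(Br)cc1OC)N1[C@H](Cc2ccccc2)COC1=O | intermediate
11 | O-dibutylboryl aldolate of 12 | COc1cc(Br)ccc1O[C@@H](C(=O)N1[C@H](Cc2ccccc2)COC1=O)[C@@H](OB(CCCC)CCCC)c1ccc(OC)c(OC)c1 | intermediate
12 | (R)-4-benzyl-3-[(2R,3S)-2-(4-bromo-2-methoxyphenoxy)-3-(3,4-dimethoxyphenyl)-3-hydroxypropanoyl]oxazolidin-2-one | COc1cc(Br)ccc1O[C@@H](C(=O)N1[C@H](Cc2ccccc2)COC1=O)[C@@H](O)c1ccc(OC)c(OC)c1 | intermediate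
13 | (R)-4-benzyl-3-[(2R,3S)-2-(4-bromo-2-methoxyphenoxy)-3-(tert-butyldimethylsilyloxy)-3-(3,4-dimethoxyphenyl)propanoyl]oxazolidin-2-one | COc1cc(Br)ccc1O[C@@H](C(=O)N1[C@H](Cc2ccccc2)COC1=O)[C@@H](O[Si](C)(C)C(C)(C)C)c1ccc(OC)c(OC)c1 | intermediate
14 | (2S,3S)-2-(4-bromo-2-methoxyphenoxy)-3-(tert-butyldimethylsilyloxy)-3-(3,4-dimethoxyphenyl)propan-1-ol | COc1cc(Br)ccc1O[C@@H](CO)[C@@H](O[Si](C)(C)C(C)(C)C)c1ccc(OC)c(OC)c1 | intermediate
15 | (2S,3S)-2-(4-bromo-2-methoxyphenoxy)-3-(tert-butyldimethylsilyloxy)-3-(3,4-dimethoxyphenyl)propyl 4-methylbenzenesulfonate | COc1cc(Br)ccc1O[C@@H](COS(=O)(=O)c1ccc(C)cc1)[C@@H](O[Si](C)(C)C(C)(C)C)c1ccc(OC)c(OC)c1 | intermediate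
16 | tert-butyl{[(1S,2S)-2-(4-bromo-2-methoxyphenoxy)-1-(3,4-dimethoxyphenyl)propoxy]}dimethylsilane | COc1cc(Br)ccc1O[C@@H](C)[C@@H](O[Si](C)(C)C(C)(C)C)c1ccc(OC)c(OC)c1 | intermediate
17 | methyl 4-{[(1S,2S)-1-(tert-butyldimethylsilyloxy)-1-(3,4-dimethoxyphenyl)propan-2-yl]oxy}-3-methoxybenzoate | COC(=O)c1ccc(O[C@@H](C)[C@@H](O[Si](C)(C)C(C)(C)C)c2ccc(OC)c(OC)c2)c(OC)c1 | intermediate
18 | methyl 4-{[(1S,2S)-1-(3,4-dimethoxyphenyl)-1-hydroxypropan-2-yl]oxy}-3-methoxybenzoate | COC(=O)c1ccc(O[C@@H](C)[C@@H](O)c2ccc(OC)c(OC)c2)c(OC)c1 | target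

**Totals**

Total step count: 10. Longest linear sequence: 10 steps (1 → 18); the other inputs (2, 6, 9) are purchased.

**Steps most likely to fail, with fallbacks**

Step 4 (aldol). Risks are sluggish addition to the electron-rich aldehyde, retro-aldol on work-up, or lower dr than usual for glycolate imides. The fallback sets out from ester 3 and replaces the auxiliary aldol by a crossed Claisen condensation followed by a catalyst-controlled reduction. The lithium enolate of 3 (LiN(SiMe3)2, 2.2 equiv, THF, −78 °C) is acylated with 3,4-dimethoxybenzoyl chloride to give the racemic, freely epimerising β-keto ester ethyl 2-(4-bromo-2-methoxyphenoxy)-3-(3,4-dimethoxyphenyl)-3-oxopropanoate F1. Asymmetric transfer hydrogenation with dynamic kinetic resolution (RuCl(p-cymene)[(R,R)-N-tosyl-1,2-diphenylethylenediamine], HCO2H/Et3N, CH2Cl2, 30 °C) reduces the aryl ketone while C2 equilibrates, giving the syn hydroxy ester ethyl (2R,3S)-2-(4-bromo-2-methoxyphenoxy)-3-(3,4-dimethoxyphenyl)-3-hydroxypropanoate F2. The (R,R) antipode is the one the usual aryl ketone model predicts for the 3S carbinol, so the assignment is confirmed by Mosher esters before scale-up. Silylation (t-BuMe2SiOTf, 2,6-lutidine) gives ethyl (2R,3S)-2-(4-bromo-2-methoxyphenoxy)-3-(tert-butyldimethylsilyloxy)-3-(3,4-dimethoxyphenyl)propanoate F3. Reduction with i-Bu2AlH (CH2Cl2, −78 → 0 °C) comes back to the route at alcohol 14.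

Step 8 (tosylate reduction). Risks are S–O cleavage that returns 14, or slow displacement at the β-branched centre. The fallback sets out from alcohol 14 and swaps the polar hydride displacement for a radical chain reduction. Iodination (I2, PPh3, imidazole, CH2Cl2, 0 °C → rt) gives tert-butyl{[(1S,2R)-2-(4-bromo-2-methoxyphenoxy)-1-(3,4-dimethoxyphenyl)-3-iodopropoxy]}dimethylsilane F4. Bu3SnH (1.1 equiv, concentrated solution in toluene, Et3B/air initiation at rt, or azobisisobutyronitrile at 80 °C) abstracts the iodine far faster than the aryl bromine. The high stannane concentration lets hydrogen transfer outrun β-scission of the aryloxy group, and the route is rejoined at 16.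

Step 9 (methoxycarbonylation). Risks are slow oxidative addition to the electron-rich aryl bromide or protodebromination. The fallback sets out from bromide 16 and uses organolithium carboxylation instead of catalysis. Bromine–lithium exchange (n-BuLi, THF, −78 °C) gives (4-{[(1S,2S)-1-(tert-butyldimethylsilyloxy)-1-(3,4-dimethoxyphenyl)propan-2-yl]oxy}-3-methoxyphenyl)lithium F5. Quenching with dry CO2 and mild acidification gives 4-{[(1S,2S)-1-(tert-butyldimethylsilyloxy)-1-(3,4-dimethoxyphenyl)propan-2-yl]oxy}-3-methoxybenzoic acid F6. O-Methylation (MeI, K2CO3, DMF, rt) comes back to the route at ester 17.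

**Further compounds**

F1 | step 4 | ethyl 2-(4-bromo-2-methoxyphenoxy)-3-(3,4-dimethoxyphenyl)-3-oxopropanoate | CCOC(=O)C(Oc1ccc(Br)cc1OC)C(=O)c1ccc(OC)c(OC)c1
F2 | step 4 | ethyl (2R,3S)-2-(4-bromo-2-methoxyphenoxy)-3-(3,4-dimethoxyphenyl)-3-hydroxypropanoate | COc1cc(Br)ccc1O[C@@H](C(=O)OCC)[C@@H](O)c1ccc(OC)c(OC)c1
F3 | step 4 | ethyl (2R,3S)-2-(4-bromo-2-methoxyphenoxy)-3-(tert-butyldimethylsilyloxy)-3-(3,4-dimethoxyphenyl)propanoate | COc1cc(Br)ccc1O[C@@H](C(=O)OCC)[C@@H](O[Si](C)(C)C(C)(C)C)c1ccc(OC)c(OC)c1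
F4 | step 8 | tert-butyl{[(1S,2R)-2-(4-bromo-2-methoxyphenoxy)-1-(3,4-dimethoxyphenyl)-3-iodopropoxy]}dimethylsilane | COc1cc(Br)ccc1O[C@@H](CI)[C@@H](O[Si](C)(C)C(C)(C)C)c1ccc(OC)c(OC)c1
F5 | step 9 | (4-{[(1S,2S)-1-(tert-butyldimethylsilyloxy)-1-(3,4-dimethoxyphenyl)propan-2-yl]oxy}-3-methoxyphenyl)lithium | [Li]c1ccc(O[C@@H](C)[C@@H](O[Si](C)(C)C(C)(C)C)c2ccc(OC)c(OC)c2)c(OC)c1
F6 | step 9 | 4-{[(1S,2S)-1-(tert-butyldimethylsilyloxy)-1-(3,4-dimethoxyphenyl)propan-2-yl]oxy}-3-methoxybenzoic acid | OC(=O)c1ccc(O[C@@H](C)[C@@H](O[Si](C)(C)C(C)(C)C)c2ccc(OC)c(OC)c2)c(OC)c1
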